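## Retrosynthetic overview

1. The butenolide is closed last by an intramolecular Horner–Wadsworth–Emmons (HWE) reaction of a C4-O-phosphonoacetate onto a C3 ketone; C3, C4 and C25 come from a glyceraldehyde acetonide unit.
2. The (6Z)-C6=C7 alkene and C24H2OH come from reductive opening of a 3-alkyl-5,6-dihydro-2H-pyran-2-one, made by ring-closing metathesis (RCM) of the C4 ester of a 2-alkylacrylic acid; the ring fixes the Z geometry.
3. The key C4–C5 bond and the only stereocentre are made by a matched Brown allylation (carbonyl allylation) of (S)-glyceraldehyde acetonide with an allyl fragment.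
4. The side-chain acid comes from dihydro-β-ionone: terminal alkyne, Zr-catalysed methylalumination/oxirane opening (E-alkene), iodide, malonate alkylation, Mannich methylenation.
5. Ring order: cyclohexene (bought in), then the dihydropyranone (temporary, opened again), then the butenolide.

Assumption: the stereocentre is (R), as encoded by the given SMILES; locants C1–C25 are those of the manoalide skeleton (C1 lactone C=O, C3 bears C25H2OH, C4 stereocentre, C6=C7 with C24H2OH on C7, C10=C11).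

## Route

Step 1
Reactants: 1 dihydro-β-ionone [4-(2,6,6-trimethylcyclohex-1-en-1-yl)butan-2-one]
Product: 3 2-(but-3-yn-1-yl)-1,3,3-trimethylcyclohex-1-ene, via enol phosphate 2 (not isolated)
Conditions: LiN(iPr)2 (1.05 equiv), THF, −78 °C; ClP(O)(OEt)2, −78 °C → rt; LiN(iPr)2 (2.3 equiv), −78 °C → rt; aq. NH4Cl
Reagents that add atoms: none
Why: kinetic deprotonation at the methyl group gives the terminal enol phosphate, which undergoes base-induced β-elimination of diethyl phosphate to the terminal alkyne (Negishi methyl ketone → alkyne protocol).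

Step 2
Reactants: 3 2-(but-3-yn-1-yl)-1,3,3-trimethylcyclohex-1-ene
Product: 6 (3E)-4-methyl-6-(2,6,6-trimethylcyclohex-1-en-1-yl)hex-3-en-1-ol, via alkenyldimethylalane 4 (not isolated), via lithium alkenylaluminate 5 (not isolated)
Conditions: Me3Al (2 equiv), Cp2ZrCl2 (0.25 equiv), ClCH2CH2Cl, rt; volatiles removed; n-BuLi, hexane/THF, −78 → 0 °C; ethylene oxide (3 equiv), 0 °C → rt; aq. NH4Cl
Reagents that add atoms: trimethylaluminium C[Al](C)C; ethylene oxide C1CO1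
Why: Zr-catalysed Negishi carboalumination adds Me and Al syn with Al at the terminal carbon, which fixes the E-trisubstituted alkene, and the alkenyl alanate opens oxirane with retention of alkene geometry.

Step 3
Reactants: 6 (3E)-4-methyl-6-(2,6,6-trimethylcyclohex-1-en-1-yl)hex-3-en-1-ol
Product: 7 2-[(3E)-6-iodo-3-methylhex-3-en-1-yl]-1,3,3-trimethylcyclohex-1-ene
Conditions: I2, PPh3, imidazole, CH2Cl2, 0 °C → rt
Reagents that add atoms: iodine II
Why: Appel-type iodination of the primary alcohol by SN2 displacement of the alkoxyphosphonium ion leaves both alkenes untouched.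

Step 4
Reactants: 7 2-[(3E)-6-iodo-3-methylhex-3-en-1-yl]-1,3,3-trimethylcyclohex-1-ene; 8 diethyl malonate
Product: 9 diethyl 2-[(3E)-4-methyl-6-(2,6,6-trimethylcyclohex-1-en-1-yl)hex-3-en-1-yl]propanedioate
Conditions: 8 (2.5 equiv), NaH (2.2 equiv), THF/DMF 3:1, 0 °C; then 7, 60 °C
Reagents that add atoms: none
Why: malonic ester alkylation (SN2 on the primary iodide), with excess malonate suppressing dialkylation.

Step 5
Reactants: 9 diethyl 2-[(3E)-4-methyl-6-(2,6,6-trimethylcyclohex-1-en-1-yl)hex-3-en-1-yl]propanedioate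
Product: 10 2-[(3E)-4-methyl-6-(2,6,6-trimethylcyclohex-1-en-1-yl)hex-3-en-1-yl]propanedioic acid
Conditions: KOH (5 equiv), EtOH/H2O 4:1, 70 °C; then cold 1 M HCl to pH 2
Reagents that add atoms: potassium hydroxide [K+].[OH-]
Why: saponification of both esters, with cold dilute acid work-up to spare the alkenes.

Step 6
Reactants: 10 2-[(3E)-4-methyl-6-(2,6,6-trimethylcyclohex-1-en-1-yl)hex-3-en-1-yl]propanedioic acid
Product: 12 (5E)-6-methyl-2-methylidene-8-(2,6,6-trimethylcyclohex-1-en-1-yl)oct-5-enoic acid, via Mannich base 11 (not isolated)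
Conditions: (CH2O)n (2 equiv), Et2NH (1.5 equiv), EtOAc, reflux
Reagents that add atoms: paraformaldehyde (reacts as formaldehyde) C=O
Why: Mannich reaction of the malonic acid with the iminium ion from CH2O/Et2NH, followed by decarboxylative elimination of Et2NH, gives the 2-substituted acrylic acid.

Step 7
Reactants: 13 (R)-solketal {[(4R)-2,2-dimethyl-1,3-dioxolan-4-yl]methanol}
Product: 14 (4S)-2,2-dimethyl-1,3-dioxolane-4-carbaldehyde
Conditions: (COCl)2, DMSO, CH2Cl2, −78 °C; iPr2NEt, −78 → −20 °C; used at once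
Reagents that add atoms: none
Why: Swern oxidation at low temperature with a hindered base keeps the α-stereocentre intact (the R → S change of descriptor is only a CIP priority change).

Step 8
Reactants: 14 (4S)-2,2-dimethyl-1,3-dioxolane-4-carbaldehyde
Product: 16 (1R)-1-[(4S)-2,2-dimethyl-1,3-dioxolan-4-yl]but-3-en-1-ol, via borinate ester 15 (not isolated)
Conditions: (+)-Ipc2BOMe [from (−)-α-pinene], allylmagnesium bromide, Et2O, 0 °C → rt; then 14, −78 °C; then 3 M NaOH, 30% H2O2, rt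
Reagents that add atoms: allylmagnesium bromide C=CC[Mg]Br
Why: Brown asymmetric allylboration (carbonyl allylation) through a chair Zimmerman–Traxler transition state, in which the reagent adds to the Re face that is also the Felkin–Anh (anti) face of the (S)-aldehyde, so this matched pair sets (R)-C4 with high diastereoselectivity and the minor diastereomer is removed by chromatography.

Step 9
Reactants: 16 (1R)-1-[(4S)-2,2-dimethyl-1,3-dioxolan-4-yl]but-3-en-1-ol; 12 (5E)-6-methyl-2-methylidene-8-(2,6,6-trimethylcyclohex-1-en-1-yl)oct-5-enoic acid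
Product: 17 (1R)-1-[(4S)-2,2-dimethyl-1,3-dioxolan-4-yl]but-3-en-1-yl (5E)-6-methyl-2-methylidene-8-(2,6,6-trimethylcyclohex-1-en-1-yl)oct-5-enoate
Conditions: DCC, DMAP (0.2 equiv), CH2Cl2, 0 °C → rt
Reagents that add atoms: none
Why: Steglich esterification acylates the C4 oxygen without breaking a bond at C4, so the configuration is retained.

Step 10
Reactants: 17 (1R)-1-[(4S)-2,2-dimethyl-1,3-dioxolan-4-yl]but-3-en-1-yl (5E)-6-methyl-2-methylidene-8-(2,6,6-trimethylcyclohex-1-en-1-yl)oct-5-enoate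
Product: 18 (6R)-6-[(4S)-2,2-dimethyl-1,3-dioxolan-4-yl]-3-[(3E)-4-methyl-6-(2,6,6-trimethylcyclohex-1-en-1-yl)hex-3-en-1-yl]-5,6-dihydro-2H-pyran-2-one
Conditions: second-generation Grubbs catalyst (H2IMes)(PCy3)Cl2Ru=CHPh (5 mol %), CH2Cl2 (5 mM), 40 °C
Reagents that add atoms: none
Why: ring-closing metathesis of the vinyl group with the acrylate methylene closes the six-membered unsaturated lactone with loss of ethylene, and the ring forces C5 and C24 cis on C6=C7 while the tri- and tetrasubstituted alkenes stay inert.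

Step 11
Reactants: 18 (6R)-6-[(4S)-2,2-dimethyl-1,3-dioxolan-4-yl]-3-[(3E)-4-methyl-6-(2,6,6-trimethylcyclohex-1-en-1-yl)hex-3-en-1-yl]-5,6-dihydro-2H-pyran-2-one
Product: 20 (1R,3Z,7E)-1-[(4S)-2,2-dimethyl-1,3-dioxolan-4-yl]-4-(hydroxymethyl)-8-methyl-10-(2,6,6-trimethylcyclohex-1-en-1-yl)deca-3,7-dien-1-ol, via lactol 19 (not isolated)
Conditions: iBu2AlH (5 equiv), CH2Cl2, −78 °C → rt; aq. potassium sodium tartrate
Reagents that add atoms: none
Why: 1,2-reduction of the unsaturated lactone through its lactol opens the ring to the (Z)-allylic alcohol and the free C4–OH, carrying over the alkene geometry fixed in the ring.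

Step 12
Reactants: 20 (1R,3Z,7E)-1-[(4S)-2,2-dimethyl-1,3-dioxolan-4-yl]-4-(hydroxymethyl)-8-methyl-10-(2,6,6-trimethylcyclohex-1-en-1-yl)deca-3,7-dien-1-ol
Product: 21 (1R,3Z,7E)-4-[(tert-butyldiphenylsilyloxy)methyl]-1-[(4S)-2,2-dimethyl-1,3-dioxolan-4-yl]-8-methyl-10-(2,6,6-trimethylcyclohex-1-en-1-yl)deca-3,7-dien-1-ol
Conditions: TBDPSCl (1.05 equiv), imidazole, CH2Cl2, 0 °C
Reagents that add atoms: tert-butyl(chloro)diphenylsilane CC(C)(C)[Si](Cl)(c1ccccc1)c1ccccc1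
Why: selective silylation of the primary allylic C24–OH over the hindered secondary C4–OH.

Step 13
Reactants: 21 (1R,3Z,7E)-4-[(tert-butyldiphenylsilyloxy)methyl]-1-[(4S)-2,2-dimethyl-1,3-dioxolan-4-yl]-8-methyl-10-(2,6,6-trimethylcyclohex-1-en-1-yl)deca-3,7-dien-1-ol; 22 diethylphosphonoacetic acid
Product: 23 (1R,3Z,7E)-4-[(tert-butyldiphenylsilyloxy)methyl]-1-[(4S)-2,2-dimethyl-1,3-dioxolan-4-yl]-8-methyl-10-(2,6,6-trimethylcyclohex-1-en-1-yl)deca-3,7-dien-1-yl 2-(diethoxyphosphoryl)acetate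
Conditions: DCC, DMAP (0.1 equiv), CH2Cl2, 0 °C → rt
Reagents that add atoms: none
Why: Steglich esterification places the HWE handle (future C1–C2) on the C4 oxygen without touching the stereocentre.

Step 14
Reactants: 23 (1R,3Z,7E)-4-[(tert-butyldiphenylsilyloxy)methyl]-1-[(4S)-2,2-dimethyl-1,3-dioxolan-4-yl]-8-methyl-10-(2,6,6-trimethylcyclohex-1-en-1-yl)deca-3,7-dien-1-yl 2-(diethoxyphosphoryl)acetate
Product: 24 (2S,3R,5Z,9E)-6-[(tert-butyldiphenylsilyloxy)methyl]-1,2-dihydroxy-10-methyl-12-(2,6,6-trimethylcyclohex-1-en-1-yl)dodeca-5,9-dien-3-yl 2-(diethoxyphosphoryl)acetate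
Conditions: AcOH/H2O/THF 4:1:1, 40 °C
Reagents that add atoms: none
Why: mild acid-catalysed acetal hydrolysis removes the terminal acetonide while the TBDPS ether, the ester and the alkenes survive.

Step 15
Reactants: 24 (2S,3R,5Z,9E)-6-[(tert-butyldiphenylsilyloxy)methyl]-1,2-dihydroxy-10-methyl-12-(2,6,6-trimethylcyclohex-1-en-1-yl)dodeca-5,9-dien-3-yl 2-(diethoxyphosphoryl)acetate
Product: 25 (2S,3R,5Z,9E)-1-(tert-butyldiphenylsilyloxy)-6-[(tert-butyldiphenylsilyloxy)methyl]-2-hydroxy-10-methyl-12-(2,6,6-trimethylcyclohex-1-en-1-yl)dodeca-5,9-dien-3-yl 2-(diethoxyphosphoryl)acetate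
Conditions: TBDPSCl (1.1 equiv), imidazole, CH2Cl2, −20 → 0 °C
Reagents that add atoms: tert-butyl(chloro)diphenylsilane CC(C)(C)[Si](Cl)(c1ccccc1)c1ccccc1
Why: chemoselective silylation of the primary C25–OH leaves only the secondary C3–OH free.

Step 16
Reactants: 25 (2S,3R,5Z,9E)-1-(tert-butyldiphenylsilyloxy)-6-[(tert-butyldiphenylsilyloxy)methyl]-2-hydroxy-10-methyl-12-(2,6,6-trimethylcyclohex-1-en-1-yl)dodeca-5,9-dien-3-yl 2-(diethoxyphosphoryl)acetate
Product: 26 (3R,5Z,9E)-1-(tert-butyldiphenylsilyloxy)-6-[(tert-butyldiphenylsilyloxy)methyl]-10-methyl-2-oxo-12-(2,6,6-trimethylcyclohex-1-en-1-yl)dodeca-5,9-dien-3-yl 2-(diethoxyphosphoryl)acetate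
Conditions: Dess–Martin periodinane, NaHCO3, CH2Cl2, 0 °C → rt
Reagents that add atoms: none
Why: Dess–Martin oxidation under buffered neutral conditions gives the C3 ketone (removing the auxiliary C3 stereocentre) without enolising toward C4.

Step 17
Reactants: 26 (3R,5Z,9E)-1-(tert-butyldiphenylsilyloxy)-6-[(tert-butyldiphenylsilyloxy)methyl]-10-methyl-2-oxo-12-(2,6,6-trimethylcyclohex-1-en-1-yl)dodeca-5,9-dien-3-yl 2-(diethoxyphosphoryl)acetate
Product: 27 (5R)-4-[(tert-butyldiphenylsilyloxy)methyl]-5-[(2Z,6E)-3-[(tert-butyldiphenylsilyloxy)methyl]-7-methyl-9-(2,6,6-trimethylcyclohex-1-en-1-yl)nona-2,6-dien-1-yl]furan-2(5H)-one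
Conditions: LiCl, iPr2NEt, MeCN, 0 °C → rt
Reagents that add atoms: none
Why: intramolecular HWE olefination under Masamune–Roush conditions closes the butenolide (C2=C3), the weak amine base leaving the (R)-C4 centre unchanged.

Step 18
Reactants: 27 (5R)-4-[(tert-butyldiphenylsilyloxy)methyl]-5-[(2Z,6E)-3-[(tert-butyldiphenylsilyloxy)methyl]-7-methyl-9-(2,6,6-trimethylcyclohex-1-en-1-yl)nona-2,6-dien-1-yl]furan-2(5H)-one
Product: 28 (6Z)-neomanoalide {(5R)-4-(hydroxymethyl)-5-[(2Z,6E)-3-(hydroxymethyl)-7-methyl-9-(2,6,6-trimethylcyclohex-1-en-1-yl)nona-2,6-dien-1-yl]furan-2(5H)-one}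
Conditions: HF·pyridine, THF/pyridine, 0 °C → rt
Reagents that add atoms: none
Why: fluoride cleavage of both silyl ethers under buffered acidic conditions does not enolise the butenolide and releases the target.

## Compound list

1 | dihydro-β-ionone, 4-(2,6,6-trimethylcyclohex-1-en-1-yl)butan-2-one | CC(=O)CCC1=C(C)CCCC1(C)C | starting material
2 | diethyl 4-(2,6,6-trimethylcyclohex-1-en-1-yl)but-1-en-2-yl phosphate | C=C(CCC1=C(C)CCCC1(C)C)OP(=O)(OCC)OCC | intermediate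
3 | 2-(but-3-yn-1-yl)-1,3,3-trimethylcyclohex-1-ene | C#CCCC1=C(C)CCCC1(C)C | intermediate
4 | dimethyl[(1E)-2-methyl-4-(2,6,6-trimethylcyclohex-1-en-1-yl)but-1-en-1-yl]alumane | C[Al](C)/C=C(\C)CCC1=C(C)CCCC1(C)C | intermediate
5 | lithium butyl(dimethyl)[(1E)-2-methyl-4-(2,6,6-trimethylcyclohex-1-en-1-yl)but-1-en-1-yl]aluminate | [Li+].CCCC[Al-](C)(C)/C=C(\C)CCC1=C(C)CCCC1(C)C | intermediate
6 | (3E)-4-methyl-6-(2,6,6-trimethylcyclohex-1-en-1-yl)hex-3-en-1-ol | CC1=C(CC/C(C)=C/CCO)C(C)(C)CCC1 | intermediate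
7 | 2-[(3E)-6-iodo-3-methylhex-3-en-1-yl]-1,3,3-trimethylcyclohex-1-ene | CC1=C(CC/C(C)=C/CCI)C(C)(C)CCC1 | intermediate
8 | diethyl malonate | CCOC(=O)CC(=O)OCC | starting material
9 | diethyl 2-[(3E)-4-methyl-6-(2,6,6-trimethylcyclohex-1-en-1-yl)hex-3-en-1-yl]propanedioate | CC1=C(CC/C(C)=C/CCC(C(=O)OCC)C(=O)OCC)C(C)(C)CCC1 | intermediate
10 | 2-[(3E)-4-methyl-6-(2,6,6-trimethylcyclohex-1-en-1-yl)hex-3-en-1-yl]propanedioic acid | CC1=C(CC/C(C)=C/CCC(C(=O)O)C(=O)O)C(C)(C)CCC1 | intermediate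
11 | 2-[(diethylamino)methyl]-2-[(3E)-4-methyl-6-(2,6,6-trimethylcyclohex-1-en-1-yl)hex-3-en-1-yl]propanedioic acid | CC1=C(CC/C(C)=C/CCC(CN(CC)CC)(C(=O)O)C(=O)O)C(C)(C)CCC1 | intermediate
12 | (5E)-6-methyl-2-methylidene-8-(2,6,6-trimethylcyclohex-1-en-1-yl)oct-5-enoic acid | CC1=C(CC/C(C)=C/CCC(=C)C(=O)O)C(C)(C)CCC1 | intermediate
13 | (R)-solketal, [(4R)-2,2-dimethyl-1,3-dioxolan-4-yl]methanol | OC[C@@H]1COC(C)(C)O1 | starting material
14 | (4S)-2,2-dimethyl-1,3-dioxolane-4-carbaldehyde, (S)-glyceraldehyde acetonide | O=C[C@@H]1COC(C)(C)O1 | intermediate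
15 | (1R)-1-[(4S)-2,2-dimethyl-1,3-dioxolan-4-yl]but-3-en-1-yl diisopinocampheylborinate, both Ipc groups from (−)-α-pinene | C=CC[C@@H](OB([C@H]1C[C@H]2C[C@@H]([C@@H]1C)C2(C)C)[C@H]1C[C@H]2C[C@@H]([C@@H]1C)C2(C)C)[C@@H]1COC(C)(C)O1 | intermediate
16 | (1R)-1-[(4S)-2,2-dimethyl-1,3-dioxolan-4-yl]but-3-en-1-ol | C=CC[C@@H](O)[C@@H]1COC(C)(C)O1 | intermediate
17 | (1R)-1-[(4S)-2,2-dimethyl-1,3-dioxolan-4-yl]but-3-en-1-yl (5E)-6-methyl-2-methylidene-8-(2,6,6-trimethylcyclohex-1-en-1-yl)oct-5-enoate | CC1=C(CC/C(C)=C/CCC(=C)C(=O)O[C@H](CC=C)[C@@H]2COC(C)(C)O2)C(C)(C)CCC1 | intermediate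
18 | (6R)-6-[(4S)-2,2-dimethyl-1,3-dioxolan-4-yl]-3-[(3E)-4-methyl-6-(2,6,6-trimethylcyclohex-1-en-1-yl)hex-3-en-1-yl]-5,6-dihydro-2H-pyran-2-one | CC1=C(CC/C(C)=C/CCC2=CC[C@H]([C@@H]3COC(C)(C)O3)OC2=O)C(C)(C)CCC1 | intermediate
19 | (6R)-6-[(4S)-2,2-dimethyl-1,3-dioxolan-4-yl]-3-[(3E)-4-methyl-6-(2,6,6-trimethylcyclohex-1-en-1-yl)hex-3-en-1-yl]-5,6-dihydro-2H-pyran-2-ol, present as its aluminium alkoxide, both C2 epimers | CC1=C(CC/C(C)=C/CCC2=CC[C@H]([C@@H]3COC(C)(C)O3)OC2O)C(C)(C)CCC1 | intermediate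
20 | (1R,3Z,7E)-1-[(4S)-2,2-dimethyl-1,3-dioxolan-4-yl]-4-(hydroxymethyl)-8-methyl-10-(2,6,6-trimethylcyclohex-1-en-1-yl)deca-3,7-dien-1-ol | CC1=C(CC/C(C)=C/CC/C(CO)=C/C[C@@H](O)[C@@H]2COC(C)(C)O2)C(C)(C)CCC1 | intermediate
21 | (1R,3Z,7E)-4-[(tert-butyldiphenylsilyloxy)methyl]-1-[(4S)-2,2-dimethyl-1,3-dioxolan-4-yl]-8-methyl-10-(2,6,6-trimethylcyclohex-1-en-1-yl)deca-3,7-dien-1-ol | CC1=C(CC/C(C)=C/CC/C(CO[Si](c2ccccc2)(c2ccccc2)C(C)(C)C)=C/C[C@@H](O)[C@@H]2COC(C)(C)O2)C(C)(C)CCC1 | intermediate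
22 | diethylphosphonoacetic acid | OC(=O)CP(=O)(OCC)OCC | starting material
23 | (1R,3Z,7E)-4-[(tert-butyldiphenylsilyloxy)methyl]-1-[(4S)-2,2-dimethyl-1,3-dioxolan-4-yl]-8-methyl-10-(2,6,6-trimethylcyclohex-1-en-1-yl)deca-3,7-dien-1-yl 2-(diethoxyphosphoryl)acetate | CC1=C(CC/C(C)=C/CC/C(CO[Si](c2ccccc2)(c2ccccc2)C(C)(C)C)=C/C[C@@H](OC(=O)CP(=O)(OCC)OCC)[C@@H]2COC(C)(C)O2)C(C)(C)CCC1 | intermediate
24 | (2S,3R,5Z,9E)-6-[(tert-butyldiphenylsilyloxy)methyl]-1,2-dihydroxy-10-methyl-12-(2,6,6-trimethylcyclohex-1-en-1-yl)dodeca-5,9-dien-3-yl 2-(diethoxyphosphoryl)acetate | CC1=C(CC/C(C)=C/CC/C(CO[Si](c2ccccc2)(c2ccccc2)C(C)(C)C)=C/C[C@@H](OC(=O)CP(=O)(OCC)OCC)[C@@H](O)CO)C(C)(C)CCC1 | intermediate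
25 | (2S,3R,5Z,9E)-1-(tert-butyldiphenylsilyloxy)-6-[(tert-butyldiphenylsilyloxy)methyl]-2-hydroxy-10-methyl-12-(2,6,6-trimethylcyclohex-1-en-1-yl)dodeca-5,9-dien-3-yl 2-(diethoxyphosphoryl)acetate | CC1=C(CC/C(C)=C/CC/C(CO[Si](c2ccccc2)(c2ccccc2)C(C)(C)C)=C/C[C@@H](OC(=O)CP(=O)(OCC)OCC)[C@@H](O)CO[Si](c2ccccc2)(c2ccccc2)C(C)(C)C)C(C)(C)CCC1 | intermediate
26 | (3R,5Z,9E)-1-(tert-butyldiphenylsilyloxy)-6-[(tert-butyldiphenylsilyloxy)methyl]-10-methyl-2-oxo-12-(2,6,6-trimethylcyclohex-1-en-1-yl)dodeca-5,9-dien-3-yl 2-(diethoxyphosphoryl)acetate | CC1=C(CC/C(C)=C/CC/C(CO[Si](c2ccccc2)(c2ccccc2)C(C)(C)C)=C/C[C@@H](OC(=O)CP(=O)(OCC)OCC)C(=O)CO[Si](c2ccccc2)(c2ccccc2)C(C)(C)C)C(C)(C)CCC1 | intermediate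
27 | (5R)-4-[(tert-butyldiphenylsilyloxy)methyl]-5-[(2Z,6E)-3-[(tert-butyldiphenylsilyloxy)methyl]-7-methyl-9-(2,6,6-trimethylcyclohex-1-en-1-yl)nona-2,6-dien-1-yl]furan-2(5H)-one | CC1=C(CC/C(C)=C/CC/C(CO[Si](c2ccccc2)(c2ccccc2)C(C)(C)C)=C/C[C@H]2OC(=O)C=C2CO[Si](c2ccccc2)(c2ccccc2)C(C)(C)C)C(C)(C)CCC1 | intermediate
28 | (6Z)-neomanoalide, (5R)-4-(hydroxymethyl)-5-[(2Z,6E)-3-(hydroxymethyl)-7-methyl-9-(2,6,6-trimethylcyclohex-1-en-1-yl)nona-2,6-dien-1-yl]furan-2(5H)-one | CC1=C(CC/C(C)=C/CC/C(=C/C[C@H]2OC(=O)C=C2CO)CO)C(C)(C)CCC1 | target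

## Step count and risks

Total step count: 18. Longest linear sequence: 16 steps (steps 1–6, then 9–18); the shorter branch is steps 7–8.

Most likely to fail, step 2 (carboalumination and oxirane opening). It uses pyrophoric Me3Al, the alanate opening of oxirane can stall, and it depends on the regiochemical purity of alkyne 3. The fallback sets out from 1 and comes back at 6, replacing steps 1 and 2 by olefination chemistry. HWE reaction of 1 with triethyl phosphonoacetate and NaH gives ethyl (2E)-3-methyl-5-(2,6,6-trimethylcyclohex-1-en-1-yl)pent-2-enoate F1 (E/Z about 4:1, the Z isomer removed by chromatography). Reduction with iBu2AlH gives (2E)-3-methyl-5-(2,6,6-trimethylcyclohex-1-en-1-yl)pent-2-en-1-ol F2. MnO2 oxidation gives (2E)-3-methyl-5-(2,6,6-trimethylcyclohex-1-en-1-yl)pent-2-enal F3. Wittig methylenation with Ph3P=CH2 gives 1,3,3-trimethyl-2-[(3E)-3-methylhexa-3,5-dien-1-yl]cyclohex-1-ene F4. Hydroboration of the terminal vinyl group with 9-BBN, then NaOH/H2O2, returns to 6.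

Step 10 (RCM). Closure onto the hindered, electron-poor 1,1-disubstituted acrylate may be slow and dimerisation through the vinyl group can compete. The fallback sets out from 16 (with iodide 7 as second input) and comes back at 18, building the alkene by Z-selective olefination and lactonisation. 16 is silylated (Et3SiCl, imidazole) to (4S)-2,2-dimethyl-4-[(1R)-1-(triethylsilyloxy)but-3-en-1-yl]-1,3-dioxolane F5, which is ozonised (O3, then PPh3) to (3R)-3-[(4S)-2,2-dimethyl-1,3-dioxolan-4-yl]-3-(triethylsilyloxy)propanal F6. Separately, 7 alkylates the sodium salt of methyl bis(2,2,2-trifluoroethyl)phosphonoacetate to give methyl (5E)-2-[bis(2,2,2-trifluoroethoxy)phosphoryl]-6-methyl-8-(2,6,6-trimethylcyclohex-1-en-1-yl)oct-5-enoate F7. Still–Gennari olefination of F6 with F7 (KN(SiMe3)2, 18-crown-6, THF, −78 °C) gives methyl (2Z,5E)-2-{(3R)-3-[(4S)-2,2-dimethyl-1,3-dioxolan-4-yl]-3-(triethylsilyloxy)propylidene}-6-methyl-8-(2,6,6-trimethylcyclohex-1-en-1-yl)oct-5-enoate F8. Bu4NF removes the silyl group and the C4 alkoxide lactonises onto the cis ester to give 18; any E-enoate cannot lactonise and is separated.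

Step 17 (butenolide closure). The base acts next to the acidic C4–H, so epimerisation is possible, and the step inherits any acyl migration suffered by 24 or 25. The fallback sets out from 21 and comes back at 27, with no acyl group next to a free hydroxyl and a neutral ring closure. 21 is protected (NaH, 4-methoxybenzyl chloride, Bu4NI) as the C4 4-methoxybenzyl ether of 21 F9. Aqueous AcOH removes the acetonide to give the C3,C25-diol F10. TBDPSCl/imidazole gives the C25 silyl ether with free C3–OH F11. Dess–Martin oxidation gives the C3 ketone F12. DDQ (CH2Cl2/pH 7 buffer) gives the C4-hydroxy C3-ketone F13. (Triphenylphosphoranylidene)ketene, Ph3P=C=C=O, in toluene at 80 °C acylates the C4–OH and closes the butenolide by intramolecular Wittig reaction, giving 27.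

## Further compounds

F1 | step 2 | ethyl (2E)-3-methyl-5-(2,6,6-trimethylcyclohex-1-en-1-yl)pent-2-enoate | CCOC(=O)/C=C(\C)CCC1=C(C)CCCC1(C)C
F2 | step 2 | (2E)-3-methyl-5-(2,6,6-trimethylcyclohex-1-en-1-yl)pent-2-en-1-ol | OC/C=C(\C)CCC1=C(C)CCCC1(C)C
F3 | step 2 | (2E)-3-methyl-5-(2,6,6-trimethylcyclohex-1-en-1-yl)pent-2-enal | O=C/C=C(\C)CCC1=C(C)CCCC1(C)C
F4 | step 2 | 1,3,3-trimethyl-2-[(3E)-3-methylhexa-3,5-dien-1-yl]cyclohex-1-ene | C=C/C=C(\C)CCC1=C(C)CCCC1(C)C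
F5 | step 10 | (4S)-2,2-dimethyl-4-[(1R)-1-(triethylsilyloxy)but-3-en-1-yl]-1,3-dioxolane | C=CC[C@@H](O[Si](CC)(CC)CC)[C@@H]1COC(C)(C)O1
F6 | step 10 | (3R)-3-[(4S)-2,2-dimethyl-1,3-dioxolan-4-yl]-3-(triethylsilyloxy)propanal | O=CC[C@@H](O[Si](CC)(CC)CC)[C@@H]1COC(C)(C)O1
F7 | step 10 | methyl (5E)-2-[bis(2,2,2-trifluoroethoxy)phosphoryl]-6-methyl-8-(2,6,6-trimethylcyclohex-1-en-1-yl)oct-5-enoate | CC1=C(CC/C(C)=C/CCC(C(=O)OC)P(=O)(OCC(F)(F)F)OCC(F)(F)F)C(C)(C)CCC1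
F8 | step 10 | methyl (2Z,5E)-2-{(3R)-3-[(4S)-2,2-dimethyl-1,3-dioxolan-4-yl]-3-(triethylsilyloxy)propylidene}-6-methyl-8-(2,6,6-trimethylcyclohex-1-en-1-yl)oct-5-enoate | CC1=C(CC/C(C)=C/CC/C(C(=O)OC)=C/C[C@@H](O[Si](CC)(CC)CC)[C@@H]2COC(C)(C)O2)C(C)(C)CCC1
F9 | step 17 | C4 4-methoxybenzyl ether of 21 | CC1=C(CC/C(C)=C/CC/C(CO[Si](c2ccccc2)(c2ccccc2)C(C)(C)C)=C/C[C@@H](OCc2ccc(OC)cc2)[C@@H]2COC(C)(C)O2)C(C)(C)CCC1
F10 | step 17 | C3,C25-diol from F9 (acetonide removed; C4 4-methoxybenzyl ether, C24 TBDPS ether) | CC1=C(CC/C(C)=C/CC/C(CO[Si](c2ccccc2)(c2ccccc2)C(C)(C)C)=C/C[C@@H](OCc2ccc(OC)cc2)[C@@H](O)CO)C(C)(C)CCC1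
F11 | step 17 | C25 TBDPS ether of F10 with free C3–OH | CC1=C(CC/C(C)=C/CC/C(CO[Si](c2ccccc2)(c2ccccc2)C(C)(C)C)=C/C[C@@H](OCc2ccc(OC)cc2)[C@@H](O)CO[Si](c2ccccc2)(c2ccccc2)C(C)(C)C)C(C)(C)CCC1
F12 | step 17 | C3 ketone from F11 (C4 4-methoxybenzyl ether, C24 and C25 TBDPS ethers) | CC1=C(CC/C(C)=C/CC/C(CO[Si](c2ccccc2)(c2ccccc2)C(C)(C)C)=C/C[C@@H](OCc2ccc(OC)cc2)C(=O)CO[Si](c2ccccc2)(c2ccccc2)C(C)(C)C)C(C)(C)CCC1
F13 | step 17 | (3R,5Z,9E)-1-(tert-butyldiphenylsilyloxy)-6-[(tert-butyldiphenylsilyloxy)methyl]-3-hydroxy-10-methyl-12-(2,6,6-trimethylcyclohex-1-en-1-yl)dodeca-5,9-dien-2-one | CC1=C(CC/C(C)=C/CC/C(CO[Si](c2ccccc2)(c2ccccc2)C(C)(C)C)=C/C[C@@H](O)C(=O)CO[Si](c2ccccc2)(c2ccccc2)C(C)(C)C)C(C)(C)CCC1
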